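**Retrosynthetic overview**
1. The target comes from its C19 silyl ether by desilylation and selective primary acetylation. Cutting C4–C5 and C9–C10 of that decalin in one stroke gives an open chain. The chain carries a C3/C4 oxirane, an E C5=C10 alkene and a C17-silylated C8=C9 alkene already joined to the E-vinyl-butenolide.
2. Enabling feature, part one: in ring B the exocyclic methylene C8=C17 lies beside C9, which is bonded to quaternary C10. The triad C17–C8–C9 is therefore the footprint of an allylsilane attacked at C9.
3. Enabling feature, part two: in ring A the equatorial C3–OH lies beside quaternary C4, the footprint of an oxirane opened at C4. The lactone carbonyl sits on C13, cross-conjugated to C11=C12, so the dienyl side chain can be in place without switching off C9.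
4. Chain assembly: C9–C11 by Stille coupling, C3=C4 by Still–Gennari olefination then Sharpless epoxidation (the only outside source of chirality), C8=C9 by carbocupration, C5=C10 by Johnson–Claisen rearrangement.
5. Ring order: butenolide (bought as 3-bromofuran-2(5H)-one), temporary oxirane, then ring A and last ring B in the same operation.

Key step: step 11

Remark: labdane numbering is used. The decalin is C1–C10 and C17 is the exocyclic methylene carbon. C18 is the methyl and C19 the oxygenated carbon on C4, C20 is the methyl on C10, C11=C12 is the side-chain alkene and C13–C16 are the butenolide carbons. Compounds 1, 2, 4, 7, 11, 16 and 17 are taken as catalogue chemicals.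

**Step 1**
Reactants: 1 pent-4-ynal; 2 isopropenylmagnesium bromide
Product: 3 (±)-2-methylhept-1-en-6-yn-3-ol
Conditions: 2 (1.3 equiv), THF, −78 → −20 °C; aq NH4Cl
Reagents that add atoms: none
Why: Grignard 1,2-addition to the aldehyde is faster at low temperature than deprotonation of the terminal alkyne, and the carbinol centre may be racemic because step 2 erases it.

**Step 2**
Reactants: 3 (±)-2-methylhept-1-en-6-yn-3-ol; 4 triethyl orthoacetate
Product: 6 ethyl (E)-4-methylnon-4-en-8-ynoate, via ketene acetal 5 (not isolated)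
Conditions: 4 (6 equiv), EtCO2H (5 mol %), 135 °C, EtOH distilled off
Reagents that add atoms: none
Why: In the Johnson orthoester Claisen rearrangement the chair transition state of 5 holds the butynyl chain equatorial, which should give the E trisubstituted C5=C10 alkene while the racemic carbinol centre disappears.

**Step 3**
Reactants: 6 ethyl (E)-4-methylnon-4-en-8-ynoate; 7 (trimethylsilyl)methylmagnesium chloride
Product: 9 ethyl (4E,8Z)-9-iodo-4-methyl-8-[(trimethylsilyl)methyl]nona-4,8-dienoate, via alkenylcopper 8 (not isolated)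
Conditions: 7 (2 equiv), CuBr·SMe2 (2 equiv), Et2O–Me2S, −30 °C; then 6, −10 → 23 °C; then I2 (2.2 equiv), THF, −40 → 0 °C; aq Na2S2O3
Reagents that add atoms: iodine, II
Why: In the Normant carbocupration the α-silyl organocopper reagent adds syn to the terminal alkyne with carbon on the inner and copper on the outer carbon, iodinolysis of 8 with retention puts iodine cis to CH2SiMe3 (C7 trans to the future C11), and organocopper reagents leave the ester alone.

**Step 4**
Reactants: 9 ethyl (4E,8Z)-9-iodo-4-methyl-8-[(trimethylsilyl)methyl]nona-4,8-dienoate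
Product: 10 (4E,8Z)-9-iodo-4-methyl-8-[(trimethylsilyl)methyl]nona-4,8-dienal
Conditions: iBu2AlH (1.05 equiv), CH2Cl2, −78 °C; aq potassium sodium tartrate
Reagents that add atoms: none
Why: Partial ester reduction with one equivalent of iBu2AlH at −78 °C stops at the aldehyde level and touches neither the alkenyl iodide nor the allylsilane.

**Step 5**
Reactants: 10 (4E,8Z)-9-iodo-4-methyl-8-[(trimethylsilyl)methyl]nona-4,8-dienal; 11 ethyl 2-[bis(2,2,2-trifluoroethoxy)phosphoryl]propanoate
Product: 12 ethyl (2Z,6E,10Z)-11-iodo-2,6-dimethyl-10-[(trimethylsilyl)methyl]undeca-2,6,10-trienoate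
Conditions: 11 (1.2 equiv), KN(SiMe3)2 (1.15 equiv), 18-crown-6 (3 equiv), THF, −78 °C
Reagents that add atoms: none
Why: In the Still–Gennari variant of the Horner–Wadsworth–Emmons reaction the trifluoroethyl phosphonate with a dissociated potassium ion eliminates under kinetic control, which should give the Z enoate and place the future C19 cis to the chain.

**Step 6**
Reactants: 12 ethyl (2Z,6E,10Z)-11-iodo-2,6-dimethyl-10-[(trimethylsilyl)methyl]undeca-2,6,10-trienoate
Product: 13 (2Z,6E,10Z)-11-iodo-2,6-dimethyl-10-[(trimethylsilyl)methyl]undeca-2,6,10-trien-1-ol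
Conditions: iBu2AlH (2.5 equiv), CH2Cl2, −78 → −20 °C; aq potassium sodium tartrate
Reagents that add atoms: none
Why: 1,2-Reduction of an enoate with excess iBu2AlH gives the allylic alcohol without change of the Z geometry.

**Step 7**
Reactants: 13 (2Z,6E,10Z)-11-iodo-2,6-dimethyl-10-[(trimethylsilyl)methyl]undeca-2,6,10-trien-1-ol
Product: 14 [(2S,3R)-3-{(3E,7Z)-8-iodo-3-methyl-7-[(trimethylsilyl)methyl]octa-3,7-dien-1-yl}-2-methyloxiran-2-yl]methanol
Conditions: Ti(OiPr)4 (10 mol %), L-(+)-diethyl tartrate (13 mol %), t-BuOOH (2 equiv, decane), 4 Å MS, CH2Cl2, −20 °C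
Reagents that add atoms: tert-butyl hydroperoxide, CC(C)(C)OO
Why: The Sharpless asymmetric epoxidation is directed by the allylic hydroxyl and so picks only the C3=C4 alkene, and the L-(+)-tartrate catalyst should give the (2S,3R)-oxirane (C4 S, C3 R) with the hydroxymethyl group cis to the chain.

**Step 8**
Reactants: 14 [(2S,3R)-3-{(3E,7Z)-8-iodo-3-methyl-7-[(trimethylsilyl)methyl]octa-3,7-dien-1-yl}-2-methyloxiran-2-yl]methanol
Product: 15 tert-butyl({(2S,3R)-3-{(3E,7Z)-8-iodo-3-methyl-7-[(trimethylsilyl)methyl]octa-3,7-dien-1-yl}-2-methyloxiran-2-yl}methoxy)dimethylsilane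
Conditions: TBSCl (1.2 equiv), imidazole (2.5 equiv), CH2Cl2, 0 → 23 °C
Reagents that add atoms: tert-butyldimethylsilyl chloride, CC(C)(C)[Si](C)(C)Cl
Why: Standard silylation of a primary alcohol gives a bulky, weakly basic ether that cannot take part in the oxirane opening of step 11.

**Step 9**
Reactants: 16 3-bromofuran-2(5H)-one; 17 (E)-1,2-bis(tributylstannyl)ethene
Product: 18 3-[(E)-2-(tributylstannyl)ethenyl]furan-2(5H)-one
Conditions: 17 (2 equiv), Pd2(dba)3·CHCl3 (2.5 mol %), AsPh3 (10 mol %), THF, 50 °C
Reagents that add atoms: none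
Why: Stille coupling of the activated α-bromobutenolide proceeds with retention of the E geometry, and the excess of 17 should hold the reaction at the single coupling.

**Step 10**
Reactants: 15 the silyl-protected iodo-oxirane; 18 3-[(E)-2-(tributylstannyl)ethenyl]furan-2(5H)-one
Product: 19 3-[(1E,3Z,7E)-10-[(2R,3S)-3-({[tert-butyl(dimethyl)silyl]oxy}methyl)-3-methyloxiran-2-yl]-8-methyl-4-[(trimethylsilyl)methyl]deca-1,3,7-trien-1-yl]furan-2(5H)-one
Conditions: 18 (1.2 equiv), Pd2(dba)3·CHCl3 (5 mol %), AsPh3 (20 mol %), NMP, 23 °C, dark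
Reagents that add atoms: none
Why: Stille coupling of an alkenyl iodide with an alkenylstannane keeps both alkene geometries and is neutral, so oxirane, silyl ether, allylsilane and butenolide should survive.

**Step 11**
Reactants: 19 the oxirane–diene–trienylsilane butenolide
Product: 21 3-[(E)-2-[(1R,4aS,5R,6R,8aR)-5-({[tert-butyl(dimethyl)silyl]oxy}methyl)-6-hydroxy-5,8a-dimethyl-2-methylidenedecahydronaphthalen-1-yl]ethenyl]furan-2(5H)-one, via beta-silyl cation 20 (not isolated)
Conditions: MeAlCl2 (3 equiv), CH2Cl2 (0.01 M), −78 °C; then Et3N, aq NaHCO3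
Reagents that add atoms: none
Why: Proposed new method: MeAlCl2 binds the oxirane oxygen, the tertiary C4–O bond opens under backside attack of the C5=C10 alkene, the charge arriving at C10 is taken up by C9 of the C8=C9 alkene, and the β-silyl cation 20 gives its Me3Si group to chloride, which leaves the C8=C17 methylene and, after work-up, the free C3 hydroxyl. The closest known reaction type is the oxirane-initiated cationic polyene bicyclisation terminated by an allylsilane (also known with an ester on the attacked carbon) together with the γ-selective SE2' substitution of pentadienylsilanes; what is new is a terminator that is the inner alkene of a silylmethyl-substituted triene ending in a butenolide. Ring A closes first, 6-endo at the oxirane (attack at the far, tertiary carbon) and 6-endo-trig at the alkene, and ring B closes last, 6-endo-trig at C8=C9, both in chair-like folds. C3 is carried over from 19 unchanged, C4 is inverted so that the silyloxymethyl group, cis to the chain on the oxirane, ends up axial, C5 and C10 arise by anti addition across the E alkene (trans fusion) on the face fixed by the chair that keeps the C3–O bond equatorial, and C9 is fixed by the C8=C9 geometry (C11 trans to C7), which places the dienyl chain equatorial. The step needs bond formation at C9 and not at C8, C12 or C14: hyperconjugation of the C17–Si bond raises the electron density at C9, C12 and C14 only, and of these only C9 is reachable through a six-membered chair (C12 and C14 would need eight- and ten-membered rings that contain E alkenes), while the lactone carbonyl on C13 is cross-conjugated and does not drain C9. The methylaluminium Lewis acid scavenges protons and so guards the silane against protodesilylation, and the bulky, weakly basic silyl ether on C19 cannot open the oxirane as a neighbouring acetate would.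

**Step 12**
Reactants: 21 the C19 silyl ether of the decalin
Product: 22 14-deoxy-11,12-didehydroandrographolide, 3-[(E)-2-[(1R,4aS,5R,6R,8aR)-6-hydroxy-5-(hydroxymethyl)-5,8a-dimethyl-2-methylidenedecahydronaphthalen-1-yl]ethenyl]furan-2(5H)-one
Conditions: HF·pyridine, pyridine, THF, 0 → 23 °C
Reagents that add atoms: none
Why: Fluoride-driven silyl ether cleavage under buffered, non-basic conditions avoids deprotonation at the doubly allylic C9, and the diol can be recrystallised to raise the enantiomeric purity if needed.

**Step 13**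
Reactants: 22 14-deoxy-11,12-didehydroandrographolide
Product: 23 19-O-acetyl-14-deoxy-11,12-didehydroandrographolide, 3-[(E)-2-[(1R,4aS,5R,6R,8aR)-5-(acetoxymethyl)-6-hydroxy-5,8a-dimethyl-2-methylidenedecahydronaphthalen-1-yl]ethenyl]furan-2(5H)-one (target)
Conditions: AcCl (1.1 equiv), 2,4,6-collidine (2 equiv), CH2Cl2, −78 → −40 °C
Reagents that add atoms: acetyl chloride, CC(=O)Cl
Why: Chemoselective acylation with acetyl chloride and a hindered pyridine base at low temperature should acetylate the primary C19 hydroxyl ahead of the secondary C3 hydroxyl that is flanked by quaternary C4.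

**Compound list**
1 | pent-4-ynal | C#CCCC=O | starting material
2 | isopropenylmagnesium bromide | C=C(C)[Mg]Br | starting material
3 | (±)-2-methylhept-1-en-6-yn-3-ol | C=C(C)C(O)CCC#C | intermediate
4 | triethyl orthoacetate | CC(OCC)(OCC)OCC | starting material
5 | ketene acetal, 3-[(1-ethoxyethenyl)oxy]-2-methylhept-1-en-6-yne (not isolated) | C=C(OCC)OC(CCC#C)C(C)=C | intermediate
6 | ethyl (E)-4-methylnon-4-en-8-ynoate | CCOC(=O)CC/C(C)=C/CCC#C | intermediate
7 | (trimethylsilyl)methylmagnesium chloride | C[Si](C)(C)C[Mg]Cl | starting material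
8 | alkenylcopper, ethyl (4E,8Z)-9-cuprio-4-methyl-8-[(trimethylsilyl)methyl]nona-4,8-dienoate (not isolated) | CCOC(=O)CC/C(C)=C/CC/C(C[Si](C)(C)C)=C/[Cu] | intermediate
9 | ethyl (4E,8Z)-9-iodo-4-methyl-8-[(trimethylsilyl)methyl]nona-4,8-dienoate | CCOC(=O)CC/C(C)=C/CC/C(C[Si](C)(C)C)=C/I | intermediate
10 | (4E,8Z)-9-iodo-4-methyl-8-[(trimethylsilyl)methyl]nona-4,8-dienal | O=CCC/C(C)=C/CC/C(C[Si](C)(C)C)=C/I | intermediate
11 | ethyl 2-[bis(2,2,2-trifluoroethoxy)phosphoryl]propanoate | CCOC(=O)C(C)P(=O)(OCC(F)(F)F)OCC(F)(F)F | starting material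
12 | ethyl (2Z,6E,10Z)-11-iodo-2,6-dimethyl-10-[(trimethylsilyl)methyl]undeca-2,6,10-trienoate | CCOC(=O)/C(C)=C\CC/C(C)=C/CC/C(C[Si](C)(C)C)=C/I | intermediate
13 | (2Z,6E,10Z)-11-iodo-2,6-dimethyl-10-[(trimethylsilyl)methyl]undeca-2,6,10-trien-1-ol | OC/C(C)=C\CC/C(C)=C/CC/C(C[Si](C)(C)C)=C/I | intermediate
14 | [(2S,3R)-3-{(3E,7Z)-8-iodo-3-methyl-7-[(trimethylsilyl)methyl]octa-3,7-dien-1-yl}-2-methyloxiran-2-yl]methanol | C[C@@]1(CO)O[C@@H]1CC/C(C)=C/CC/C(C[Si](C)(C)C)=C/I | intermediate
15 | tert-butyldimethylsilyl ether of 14, (2S,3R)-oxirane | C[C@@]1(CO[Si](C)(C)C(C)(C)C)O[C@@H]1CC/C(C)=C/CC/C(C[Si](C)(C)C)=C/I | intermediate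
16 | 3-bromofuran-2(5H)-one | O=C1OCC=C1Br | starting material
17 | (E)-1,2-bis(tributylstannyl)ethene | CCCC[Sn](CCCC)(CCCC)/C=C/[Sn](CCCC)(CCCC)CCCC | starting material
18 | 3-[(E)-2-(tributylstannyl)ethenyl]furan-2(5H)-one | CCCC[Sn](CCCC)(CCCC)/C=C/C1=CCOC1=O | intermediate
19 | 3-[(1E,3Z,7E)-10-[(2R,3S)-3-({[tert-butyl(dimethyl)silyl]oxy}methyl)-3-methyloxiran-2-yl]-8-methyl-4-[(trimethylsilyl)methyl]deca-1,3,7-trien-1-yl]furan-2(5H)-one | C[C@@]1(CO[Si](C)(C)C(C)(C)C)O[C@@H]1CC/C(C)=C/CC/C(C[Si](C)(C)C)=C/C=C/C1=CCOC1=O | intermediate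
20 | bicyclic C8 β-silyl cation with the C3 oxygen bound to MeAlCl2 (zwitterion, not isolated) | C[Si](C)(C)C[C+]1CC[C@@H]2[C@](C)(CO[Si](C)(C)C(C)(C)C)[C@H](O[Al-](C)(Cl)Cl)CC[C@@]2(C)[C@@H]1/C=C/C1=CCOC1=O | intermediate
21 | 19-O-(tert-butyldimethylsilyl)-14-deoxy-11,12-didehydroandrographolide, (1R,4aS,5R,6R,8aR) | C=C1CC[C@@H]2[C@](C)(CO[Si](C)(C)C(C)(C)C)[C@H](O)CC[C@@]2(C)[C@@H]1/C=C/C1=CCOC1=O | intermediate
22 | 14-deoxy-11,12-didehydroandrographolide, (1R,4aS,5R,6R,8aR) | C=C1CC[C@@H]2[C@](C)(CO)[C@H](O)CC[C@@]2(C)[C@@H]1/C=C/C1=CCOC1=O | intermediate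
23 | 19-O-acetyl-14-deoxy-11,12-didehydroandrographolide, (1R,4aS,5R,6R,8aR) | C=C1CC[C@@H]2[C@](C)(COC(C)=O)[C@H](O)CC[C@@]2(C)[C@@H]1/C=C/C1=CCOC1=O | target

**Step count**
Total step count: 13.
Longest linear sequence: 12 (steps 1–8 and 10–13). Step 9 is a one-step side branch.

**Steps most likely to fail**

*Step 11 (the labelled step).*
- What may go wrong: proton loss or a hydride shift after oxirane opening before ring B has closed, protodesilylation of the trienylsilane, attack of the cation at a remote position of the triene, or Lewis-acid-induced oligomerisation of the tetraene.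
- Scope of the fallback: it uses known chemistry only, sets out from 15 and comes back at 21. The side chain is kept out of conjugation during the cyclisation and is built afterwards onto the bought butenolide ring, so ring B is still the last ring closed.
- Cyclisation substrate: methoxycarbonylation of 15 (Pd(PPh3)4, CO 1 atm, MeOH, Et3N, DMF, 50 °C) should give the methyl (Z)-3-(silylmethyl)enoate F1.
- Cyclisation: SnCl4 or MeAlCl2 in CH2Cl2 at −78 °C is the established oxirane-initiated bicyclisation ended by an ester-bearing allylsilane. It should give the bicyclic β,γ-unsaturated ester F2 with the same five stereocentres.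
- Side chain: iBu2AlH should give the C3,C11-diol F3. TEMPO/PhI(OAc)2 should oxidise only the primary alcohol to the aldehyde F4.
- Coupling: Takai-type olefination with Cl2CHBpin, CrCl2 and LiI should give the (E)-vinylboronate F5. Suzuki coupling of F5 with 16 (Pd(dppf)Cl2, K3PO4, THF–H2O, 23 °C) returns to 21.

*Step 3.*
- What may go wrong: sluggish addition of the stabilised α-silyl organocopper reagent, competing deprotonation of the alkyne, erosion of regiocontrol, or attack of residual Grignard reagent on the ester.
- The fallback sets out from 6 and comes back at 9, and it replaces carbocupration by borylcupration.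
- Copper-catalysed borylative alkylation (CuCl, Xantphos, B2pin2, LiOtBu, ICH2SiMe3, THF, 23 °C) adds boron to the terminal carbon and copper to the inner carbon in syn fashion. The alkenylcopper is then alkylated with retention, which should give the alkenylboronate F6.
- Iododeboronation with retention (I2, aq NaOH, THF, 0 °C, short contact) returns to 9.

*Step 10.*
- What may go wrong: slow transmetalation at the hindered trisubstituted iodide, homocoupling or protodestannylation of 18, and geometric isomerisation or a sigmatropic hydrogen shift of the tetraene during a long reaction or purification.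
- The fallback sets out from 15 and comes back at 19, and it moves the last bond from C9–C11 to C12–C13.
- Stille coupling of 15 with excess 17 should give the dienylstannane F7.
- F7 is then coupled with the more reactive electrophile 16 (Pd2(dba)3·CHCl3, AsPh3, NMP, 23 °C) to return to 19. Compound 18 is not needed in this variant.

**Further compounds**
F1 | step 11 | methyl (2Z,6E)-9-[(2R,3S)-3-({[tert-butyl(dimethyl)silyl]oxy}methyl)-3-methyloxiran-2-yl]-7-methyl-3-[(trimethylsilyl)methyl]nona-2,6-dienoate | C[C@@]1(CO[Si](C)(C)C(C)(C)C)O[C@@H]1CC/C(C)=C/CC/C(C[Si](C)(C)C)=C/C(=O)OC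
F2 | step 11 | methyl (1R,4aS,5R,6R,8aR)-5-({[tert-butyl(dimethyl)silyl]oxy}methyl)-6-hydroxy-5,8a-dimethyl-2-methylidenedecahydronaphthalene-1-carboxylate | C=C1CC[C@@H]2[C@](C)(CO[Si](C)(C)C(C)(C)C)[C@H](O)CC[C@@]2(C)[C@@H]1C(=O)OC
F3 | step 11 | C3,C11-diol, the 1-(hydroxymethyl)decalin with the configuration of F2 | C=C1CC[C@@H]2[C@](C)(CO[Si](C)(C)C(C)(C)C)[C@H](O)CC[C@@]2(C)[C@@H]1CO
F4 | step 11 | C11 aldehyde, the decalin-1-carbaldehyde with the configuration of F2 | C=C1CC[C@@H]2[C@](C)(CO[Si](C)(C)C(C)(C)C)[C@H](O)CC[C@@]2(C)[C@@H]1C=O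
F5 | step 11 | (E)-vinylboronate, pinacol ester of the (E)-2-(decalin-1-yl)ethenylboronic acid with the configuration of 21 | C=C1CC[C@@H]2[C@](C)(CO[Si](C)(C)C(C)(C)C)[C@H](O)CC[C@@]2(C)[C@@H]1/C=C/B1OC(C)(C)C(C)(C)O1
F6 | step 3 | ethyl (4E,8Z)-4-methyl-9-(4,4,5,5-tetramethyl-1,3,2-dioxaborolan-2-yl)-8-[(trimethylsilyl)methyl]nona-4,8-dienoate | CCOC(=O)CC/C(C)=C/CC/C(C[Si](C)(C)C)=C/B1OC(C)(C)C(C)(C)O1
F7 | step 10 | tributyl[(1E,3Z,7E)-10-[(2R,3S)-3-({[tert-butyl(dimethyl)silyl]oxy}methyl)-3-methyloxiran-2-yl]-8-methyl-4-[(trimethylsilyl)methyl]deca-1,3,7-trien-1-yl]stannane | C[C@@]1(CO[Si](C)(C)C(C)(C)C)O[C@@H]1CC/C(C)=C/CC/C(C[Si](C)(C)C)=C/C=C/[Sn](CCCC)(CCCC)CCCC
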